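(The readings are simulated with made-up constants, noise included.)

I was asked how much target stands after 2.0 h in a row of flasks that differ in their charge of free catalyst.

| setting | Sunday's | Friday's | east | south-west | north | north-east | south |
|---|---|---|---|---|---|---|---|
| starting material | 0.40 M | 0.40 M | 0.40 M | 0.40 M | 0.40 M | 0.40 M | 0.40 M |
| free catalyst | 0.022 mM | 2.7 mM | 0.040 mM | 0.12 mM | 0.40 mM | 1.2 mM | 4.0 mM |
| added ligand | 0.31 mM | 0.31 mM | 0.31 mM | 0.31 mM | 0.31 mM | 0.31 mM | 0.31 mM |
| remark | run made earlier | run made earlier |  |  |  |  |  |
| time |  |  | 2.0 h | 2.0 h | 2.0 h | 2.0 h | 2.0 h |

| run | time / min | target / % |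
|---|---|---|
| Sunday's | 10.0 | 1.1 |
| Sunday's | 30.0 | 4.1 |
| Sunday's | 50.0 | 5.1 |
| Sunday's | 80.0 | 5.4 |
| Friday's | 10.0 | 32.9 |
| Friday's | 30.0 | 33.7 |
| Friday's | 50.0 | 34.8 |
| Friday's | 80.0 | 32.6 |

(scatter of a reading: 1 percentage point)

- [target] at the end for east, south-west, north, north-east, south, in this order
- the course of these numbers from the first flask to the last (falls all the way / falls, then rises / rises all the way / rises, then falls / hardly changes)

I ordered the runs by how quickly they finished. Friday's run, with 2.7 mM of free catalyst, was the faster of the two: it already showed 32.9% at 10.0 min, and its later readings wandered by about twice the scatter of 1 percentage point. I read that as a ceiling of 0.134 M of target. Sunday's run, with 0.022 mM, was slower: its readings climbed until about 50.0 min and stood at 5.4% by 80.0 min. That is lower than Friday's level from the same charge of starting material, so I took Sunday's stop to come from its catalyst ceasing to work, not from the ceiling. The asked time was the last rung, longer than the time of Sunday's last reading, so I reckoned with end states.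

Sunday's plateau divided by its catalyst gave the turnover capacity (the turnover number), the target made per catalyst charged before it stops: 982. The reading carries its scatter of 1 point. I then took capacity times charge over ceiling as a load, with one as the balanced case. East stood at 0.293 and south-west at 0.879, while north stood at 2.93. Below one I expected capacity times charge, 0.0393 M for east and 0.118 M for south-west, and above one the ceiling.

The forecast gave 0.037 M, 0.083 M, 0.128 M, 0.134 M and 0.134 M, lower than mine at south-west, and a course that rises all the way, reasoning that “Friday reaches that ceiling; Sunday's catalyst dies first”. The flasks gave 0.0388 M, 0.0624 M, 0.0964 M, 0.125 M and 0.135 M, a course that rises all the way.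

    free catalyst + added ligand ⇌ idle complex, settled at all times (K = 3700 M⁻¹)
    target ⇌ isomer of the product (K = 0.459, k = 0.00455 s⁻¹)
    free catalyst + target → spent catalyst (k = 0.0409 M⁻¹ s⁻¹)
    starting material + free catalyst ⇌ target + free catalyst, rate k4*[starting material]*[free catalyst] forward; the back reaction follows from the equilibrium constant (K = 0.687, k = 1.56 M⁻¹ s⁻¹)
    isomer of the product + free catalyst ⇌ starting material + free catalyst, rate k5*[free catalyst]*[isomer of the product] forward; the back reaction follows from the equilibrium constant (k = 6.15 M⁻¹ s⁻¹)

In east, target and isomer of the product relaxed by their own step alone, both ways together, with a half-life of 0.799 min, short against 2.0 h, and the flask ended with 9.70% of target beside 4.45% of isomer of the product. Counted in target, east gave 970 turnovers per catalyst charged against Sunday's 982, but north gave 241, fewer, and stopped at 0.0964 M, below the ceiling, with spent catalyst at >99.9% of its charge.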